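**Retrosynthetic overview**
Ring letters: A = 3,5-dihydroxyphenoxy ring; B and C = the two benzo rings of the dibenzofuran (B carries the A–O ether, C is fused to the dioxin); D = the other benzo ring of the dioxin; E–F = the biaryl; G and H = the two terminal aryloxy rings.
Last events: fifteen-fold O-demethylation ⇐ closure of the 1,4-dioxin ring by a biomimetic dehydrogenative phenol C–O coupling (ring C hydroxyl oxygen to the free C–H carbon of ring D), copying the presumed phlorethol-to-eckol cyclisation.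
Enabling feature: ring D is a phloroglucinol-derived tetraoxygenated ring whose only C–H carbon next to the pre-formed C–O–D diaryl ether oxygen lies para to a free ring D hydroxyl, so two-electron oxidation makes exactly that carbon electrophilic where the neighbouring ring C hydroxyl reaches it through a six-membered ring.
The cyclisation substrate comes from a copper-mediated ether union of a left half (rings A–C) and a right half (rings D–H), each carrying a formyl group that one double Baeyer–Villiger oxidation turns into the two phenols required; rings D and G both derive from fluoroaldehyde 4 by SNAr, the E–F biaryl from an Ullmann homocoupling of two molecules of iodide 8.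
Ring formation order: all benzene rings are bought; the furan ring is closed first (SNAr ether, then Pd-catalysed C–H arylation, step 15) and the 1,4-dioxin ring last (step 22).

Key step: step 22

Assumption: the target has no stereocentre; the tetra-ortho-substituted E–F biaryl axis carries no descriptor in the target structure and is carried through as the racemate.

**Route**

Step 1
Reactants: 1 2-bromo-1-fluoro-4-methoxybenzene
Product: 4 3-bromo-2-fluoro-5-methoxybenzaldehyde, via aryllithium 2 (not isolated), via lithium aminoalkoxide 3 (not isolated)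
Conditions: LiN(i-Pr)2, THF, −78 °C; DMF, −78 to 0 °C; aq. HCl
Reagents that add atoms: N,N-dimethylformamide CN(C)C=O
Why: Directed ortho-lithiation then formylation: the amide base should remove the proton ortho to fluorine (the other ortho position carries bromine), the most acidic C–H of 1, and the aryllithium adds to DMF to give the aldehyde on work-up.

Step 2
Reactants: 5 3,5-dimethoxyphenol
Product: 6 1,3-dimethoxy-5-(methoxymethoxy)benzene
Conditions: MOMCl, i-Pr2NEt, CH2Cl2, 0 °C to rt
Reagents that add atoms: chloromethyl methyl ether COCCl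
Why: Base-mediated O-alkylation of the phenol (MOM acetal protection), which also installs the directing group for the next step.

Step 3
Reactants: 6 1,3-dimethoxy-5-(methoxymethoxy)benzene
Product: 8 2-iodo-1,5-dimethoxy-3-(methoxymethoxy)benzene, via aryllithium 7 (not isolated)
Conditions: n-BuLi, THF, 0 °C; I2, −78 °C to rt
Reagents that add atoms: iodine II
Why: Directed ortho-metalation followed by iodination: the chelating OMOM group should steer lithiation to the carbon between OMOM and OMe, which fixes the oxygen pattern of rings E and F.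

Step 4
Reactants: 8 2-iodo-1,5-dimethoxy-3-(methoxymethoxy)benzene (2 equiv; the second molecule is entered below)
Product: 9 2,2'-bis(methoxymethoxy)-4,4',6,6'-tetramethoxy-1,1'-biphenyl
Conditions: Cu powder (activated, excess), DMF, 150 °C
Reagents that add atoms: a second molecule of 8, 2-iodo-1,5-dimethoxy-3-(methoxymethoxy)benzene COCOc1cc(OC)cc(OC)c1I
Why: Classical Ullmann reductive homocoupling on copper metal, in which two molecules of aryl iodide 8 are joined at their iodine-bearing carbons, a standard entry to tetra-ortho-oxygenated biaryls; the axis forms as the racemate.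

Step 5
Reactants: 9 2,2'-bis(methoxymethoxy)-4,4',6,6'-tetramethoxy-1,1'-biphenyl
Product: 10 4,4',6,6'-tetramethoxy-2'-(methoxymethoxy)-[1,1'-biphenyl]-2-ol
Conditions: HCl (cat.), MeOH/CH2Cl2, 0 °C, stopped at partial conversion (unreacted 9 recycled)
Reagents that add atoms: none
Why: Acid-catalysed acetal methanolysis run to partial conversion: the two MOM groups are equivalent, so this desymmetrisation is statistical and recovered 9 is recycled.

Step 6
Reactants: 10 4,4',6,6'-tetramethoxy-2'-(methoxymethoxy)-[1,1'-biphenyl]-2-ol; 4 3-bromo-2-fluoro-5-methoxybenzaldehyde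
Product: 11 3-bromo-5-methoxy-2-{[4,4',6,6'-tetramethoxy-2'-(methoxymethoxy)-[1,1'-biphenyl]-2-yl]oxy}benzaldehyde
Conditions: Cs2CO3, DMF, 90 °C
Reagents that add atoms: none
Why: Nucleophilic aromatic substitution (SNAr) of the fluoride ortho to the formyl group by the phenoxide of 10, which builds ring G; the bromide, meta to the aldehyde, is not activated and stays.

Step 7
Reactants: 11 bromoaldehyde from step 6 (rings E–G); 12 2,4,6-trimethoxyphenol
Product: 13 5-methoxy-2-{[4,4',6,6'-tetramethoxy-2'-(methoxymethoxy)-[1,1'-biphenyl]-2-yl]oxy}-3-(2,4,6-trimethoxyphenoxy)benzaldehyde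
Conditions: CuI (20 mol %), picolinic acid, K3PO4, DMSO, 100 °C
Reagents that add atoms: none
Why: Copper-catalysed Ullmann diaryl ether synthesis, for which the picolinic acid system tolerates ortho-substituted partners such as 2,6-dialkoxyphenols; the aldehyde is inert.

Step 8
Reactants: 13 aldehyde from step 7 (rings E–H)
Product: 15 5-methoxy-2-{[4,4',6,6'-tetramethoxy-2'-(methoxymethoxy)-[1,1'-biphenyl]-2-yl]oxy}-3-(2,4,6-trimethoxyphenoxy)phenol, via aryl formate 14 (not isolated)
Conditions: mCPBA, NaHCO3, CH2Cl2, 0 °C to rt; then K2CO3 (cat.), MeOH, rt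
Reagents that add atoms: meta-chloroperoxybenzoic acid OOC(=O)c1cccc(Cl)c1
Why: Baeyer–Villiger (Dakin-type) oxidation in which the electron-rich ortho-aryloxy aryl group should migrate in preference to hydride, followed by mild methanolysis of formate 14.

Step 9
Reactants: 15 phenol from step 8
Product: 16 2-[2,4-dimethoxy-6-(2,4,6-trimethoxyphenoxy)phenoxy]-4,4',6,6'-tetramethoxy-2'-(methoxymethoxy)-1,1'-biphenyl
Conditions: MeI, K2CO3, DMF, rt
Reagents that add atoms: iodomethane CI
Why: Williamson O-methylation of the phenol, which completes ring G as a fully methylated unit that cannot be oxidised in the key step.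

Step 10
Reactants: 16 MOM ether from step 9
Product: 17 2'-[2,4-dimethoxy-6-(2,4,6-trimethoxyphenoxy)phenoxy]-4,4',6,6'-tetramethoxy-[1,1'-biphenyl]-2-ol
Conditions: HCl, MeOH/THF, 50 °C
Reagents that add atoms: none
Why: Acidic methanolysis of the MOM acetal; aryl methyl ethers and diaryl ethers are stable to these conditions.

Step 11
Reactants: 17 phenol from step 10; 4 3-bromo-2-fluoro-5-methoxybenzaldehyde
Product: 18 3-bromo-2-({2'-[2,4-dimethoxy-6-(2,4,6-trimethoxyphenoxy)phenoxy]-4,4',6,6'-tetramethoxy-[1,1'-biphenyl]-2-yl}oxy)-5-methoxybenzaldehyde (right half)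
Conditions: Cs2CO3, DMSO, 100 °C
Reagents that add atoms: none
Why: Second SNAr on fluoroaldehyde 4, now building ring D; the ortho-formyl group activates fluoride displacement and is kept as the latent ring D hydroxyl, the bromide as the handle for the union.

Step 12
Reactants: 19 4-(benzyloxy)-3-methoxybenzaldehyde
Product: 20 4-(benzyloxy)-2-bromo-5-methoxybenzaldehyde
Conditions: Br2, NaOAc, AcOH, rt
Reagents that add atoms: bromine BrBr
Why: Electrophilic aromatic bromination para to the methoxy group, as in the known bromination of veratraldehyde-type ethers; acetate buffers HBr and spares the benzyl ether.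

Step 13
Reactants: 20 4-(benzyloxy)-2-bromo-5-methoxybenzaldehyde
Product: 22 4-(benzyloxy)-2-bromo-5-methoxyphenol, via aryl formate 21 (not isolated)
Conditions: mCPBA, CH2Cl2, rt; then K2CO3 (cat.), MeOH, rt
Reagents that add atoms: meta-chloroperoxybenzoic acid OOC(=O)c1cccc(Cl)c1
Why: Baeyer–Villiger oxidation of a para-alkoxybenzaldehyde (aryl migration) and methanolysis of formate 21.

Step 14
Reactants: 22 4-(benzyloxy)-2-bromo-5-methoxyphenol; 23 2-fluoro-4,6-dimethoxybenzaldehyde
Product: 24 2-[4-(benzyloxy)-2-bromo-5-methoxyphenoxy]-4,6-dimethoxybenzaldehyde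
Conditions: Cs2CO3, DMSO, 120 °C
Reagents that add atoms: none
Why: SNAr of the fluoride ortho to the aldehyde by the phenoxide of 22; the aryl bromide does not take part under copper-free conditions.

Step 15
Reactants: 24 diaryl ether from step 14
Product: 25 2-(benzyloxy)-3,7,9-trimethoxydibenzo[b,d]furan-6-carbaldehyde
Conditions: Pd(OAc)2 (5 mol %), PCy3·HBF4, K2CO3, PivOH (cat.), DMA, 120 °C
Reagents that add atoms: none
Why: Palladium-catalysed intramolecular direct C–H arylation (concerted metalation–deprotonation): zerovalent palladium inserts into the C–Br bond and the only free carbon ortho to the ether oxygen on the aldehyde ring, flanked by two oxygen substituents, is palladated, closing the five-membered furan ring.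

Step 16
Reactants: 25 aldehyde from step 15
Product: 27 2-(benzyloxy)-3,7,9-trimethoxydibenzo[b,d]furan-6-ol, via aryl formate 26 (not isolated)
Conditions: mCPBA, NaHCO3, CH2Cl2, 0 °C to rt; then K2CO3 (cat.), MeOH, rt
Reagents that add atoms: meta-chloroperoxybenzoic acid OOC(=O)c1cccc(Cl)c1
Why: Baeyer–Villiger oxidation of an aldehyde flanked by two oxygen substituents (aryl migration) and methanolysis of formate 26.

Step 17
Reactants: 27 phenol from step 16; 28 1-bromo-3,5-dimethoxybenzene
Product: 29 2-(benzyloxy)-6-(3,5-dimethoxyphenoxy)-3,7,9-trimethoxydibenzo[b,d]furan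
Conditions: CuI (10 mol %), picolinic acid, K3PO4, DMSO, 100 °C
Reagents that add atoms: none
Why: Copper-catalysed Ullmann diaryl ether synthesis between a 2,6-dioxygenated phenol and an unhindered aryl bromide, the favourable pairing for this coupling; it attaches ring A.

Step 18
Reactants: 29 benzyl ether from step 17
Product: 30 6-(3,5-dimethoxyphenoxy)-3,7,9-trimethoxydibenzo[b,d]furan-2-ol
Conditions: H2 (1 atm), Pd/C, EtOAc/MeOH, rt
Reagents that add atoms: none
Why: Hydrogenolysis of the benzyl ether on Pd/C; no other group in 29 is reducible under these conditions.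

Step 19
Reactants: 30 phenol from step 18
Product: 32 6-(3,5-dimethoxyphenoxy)-2-hydroxy-3,7,9-trimethoxydibenzo[b,d]furan-1-carbaldehyde (left half), via hydroxymethylphenol 31 (not isolated)
Conditions: MgCl2, Et3N, (CH2O)n, MeCN, reflux; aq. HCl
Reagents that add atoms: paraformaldehyde (as formaldehyde) C=O
Why: Magnesium-mediated ortho-formylation of a phenol (Casnati–Skattebøl): the magnesium phenoxide should deliver formaldehyde to the only free ortho carbon (the other carries OMe), and salicyl alcohol 31 is oxidised in the flask by hydride transfer to a second formaldehyde.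

Step 20
Reactants: 32 left half (rings A–C); 18 right half (rings D–H)
Product: 33 2-[2-({2'-[2,4-dimethoxy-6-(2,4,6-trimethoxyphenoxy)phenoxy]-4,4',6,6'-tetramethoxy-[1,1'-biphenyl]-2-yl}oxy)-3-formyl-5-methoxyphenoxy]-6-(3,5-dimethoxyphenoxy)-3,7,9-trimethoxydibenzo[b,d]furan-1-carbaldehyde
Conditions: CuI (30 mol %), 2,2,6,6-tetramethylheptane-3,5-dione, Cs2CO3, NMP, 110 °C
Reagents that add atoms: none
Why: Copper-mediated Ullmann diaryl ether synthesis joining the two halves; only one ring C oxygen is present as a phenol (its neighbour is still a formyl carbon), so the C–O–D ether is placed without regiochemical ambiguity.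

Step 21
Reactants: 33 dialdehyde from step 20
Product: 35 2-[2-({2'-[2,4-dimethoxy-6-(2,4,6-trimethoxyphenoxy)phenoxy]-4,4',6,6'-tetramethoxy-[1,1'-biphenyl]-2-yl}oxy)-3-hydroxy-5-methoxyphenoxy]-6-(3,5-dimethoxyphenoxy)-3,7,9-trimethoxydibenzo[b,d]furan-1-ol, via bis-formate 34 (not isolated)
Conditions: mCPBA (3 equiv), NaHCO3, CH2Cl2, 0 °C to rt; then K2CO3 (cat.), MeOH, 0 °C, under Ar
Reagents that add atoms: meta-chloroperoxybenzoic acid OOC(=O)c1cccc(Cl)c1
Why: Twofold Baeyer–Villiger oxidation of ortho-aryloxybenzaldehydes (aryl migration) and methanolysis of bis-formate 34, which turns both activating formyl groups at once into the two phenols of the cyclisation substrate.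

Step 22
Reactants: 35 seco-diphenol from step 21
Product: 37 dioxin-closed pentadeca-O-methyl ether of the target (free hydroxyl on ring D ortho to the ring E ether), via cyclohexadienone 36 (not isolated)
Conditions: PhI(OAc)2 (1.05 equiv), (CF3)2CHOH/CH2Cl2, −20 °C, 2 mM
Reagents that add atoms: none
Why: Proposed new method: ligand exchange of the ring D phenol of 35 at trivalent iodine and loss of iodobenzene should give a phenoxonium ion whose charge sits on the para carbon (the ring D C–H flanked by the methoxy-bearing carbon and the diaryl ether carbon); the ring C hydroxyl, held next to that carbon by the existing C–O–D ether, adds there to give cyclohexa-2,5-dienone 36, which loses the proton from its sp3 carbon and rearomatises to 37. The closest known reaction types are the hypervalent-iodine oxidative para-functionalisation and dearomatising cyclisation of phenols by oxygen nucleophiles and the oxidative phenol C–O coupling assumed for the biosynthesis of eckol-type dibenzodioxins from phlorethols; closure of a dibenzo-1,4-dioxin in this way has not been shown. The single ring formed is the six-membered 1,4-dioxin, closed in 6-exo-trig fashion by oxygen attack on the cationic sp2 carbon. No stereocentre results, since the sp3 centre of 36 is erased on tautomerisation. The step needs oxidation of the ring D phenol in preference to the ring C phenol and attack at the para carbon only: the ring C hydroxyl is buried in the dibenzofuran bay and hydrogen-bonded to the facing methoxy group while the ring D hydroxyl is exposed, and the tether can reach no other position of the ring D cation. The non-nucleophilic solvent, one equivalent of oxidant, low temperature and high dilution guard against solvent capture, over-oxidation of 37 and dimerisation.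

Step 23
Reactants: 37 dioxin from step 22
Product: 39 CNP0192765.0, via dibromoboryl ether 38 (not isolated)
Conditions: BBr3 (excess), CH2Cl2, −78 °C to rt; then H2O, 0 °C
Reagents that add atoms: none
Why: Lewis acid cleavage of aryl methyl ethers with BBr3 (SN2 attack of bromide on each O-methyl group); diaryl ether, dibenzofuran and dibenzodioxin C–O bonds are not cleaved, and hydrolysis of borate 38 releases the hexadecaphenol.

**Compound list**

1 | 2-bromo-1-fluoro-4-methoxybenzene | COc1ccc(F)c(Br)c1 | starting material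
2 | (3-bromo-2-fluoro-5-methoxyphenyl)lithium | [Li]c1cc(OC)cc(Br)c1F | intermediate
3 | lithium (3-bromo-2-fluoro-5-methoxyphenyl)(dimethylamino)methanolate (racemic) | [Li]OC(N(C)C)c1cc(OC)cc(Br)c1F | intermediate
4 | 3-bromo-2-fluoro-5-methoxybenzaldehyde | O=Cc1cc(OC)cc(Br)c1F | intermediate
5 | 3,5-dimethoxyphenol | COc1cc(O)cc(OC)c1 | starting material
6 | 1,3-dimethoxy-5-(methoxymethoxy)benzene | COCOc1cc(OC)cc(OC)c1 | intermediate
7 | [2,4-dimethoxy-6-(methoxymethoxy)phenyl]lithium | [Li]c1c(OC)cc(OC)cc1OCOC | intermediate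
8 | 2-iodo-1,5-dimethoxy-3-(methoxymethoxy)benzene | COCOc1cc(OC)cc(OC)c1I | intermediate
9 | 2,2'-bis(methoxymethoxy)-4,4',6,6'-tetramethoxy-1,1'-biphenyl | COCOc1cc(OC)cc(OC)c1-c1c(OC)cc(OC)cc1OCOC | intermediate
10 | 4,4',6,6'-tetramethoxy-2'-(methoxymethoxy)-[1,1'-biphenyl]-2-ol | COCOc1cc(OC)cc(OC)c1-c1c(O)cc(OC)cc1OC | intermediate
11 | 3-bromo-5-methoxy-2-{[4,4',6,6'-tetramethoxy-2'-(methoxymethoxy)-[1,1'-biphenyl]-2-yl]oxy}benzaldehyde | O=Cc1cc(OC)cc(Br)c1Oc1cc(OC)cc(OC)c1-c1c(OC)cc(OC)cc1OCOC | intermediate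
12 | 2,4,6-trimethoxyphenol | COc1cc(OC)c(O)c(OC)c1 | starting material
13 | 5-methoxy-2-{[4,4',6,6'-tetramethoxy-2'-(methoxymethoxy)-[1,1'-biphenyl]-2-yl]oxy}-3-(2,4,6-trimethoxyphenoxy)benzaldehyde | O=Cc1cc(OC)cc(Oc2c(OC)cc(OC)cc2OC)c1Oc1cc(OC)cc(OC)c1-c1c(OC)cc(OC)cc1OCOC | intermediate
14 | formate ester of phenol 15 | O=COc1cc(OC)cc(Oc2c(OC)cc(OC)cc2OC)c1Oc1cc(OC)cc(OC)c1-c1c(OC)cc(OC)cc1OCOC | intermediate
15 | 5-methoxy-2-{[4,4',6,6'-tetramethoxy-2'-(methoxymethoxy)-[1,1'-biphenyl]-2-yl]oxy}-3-(2,4,6-trimethoxyphenoxy)phenol | Oc1cc(OC)cc(Oc2c(OC)cc(OC)cc2OC)c1Oc1cc(OC)cc(OC)c1-c1c(OC)cc(OC)cc1OCOC | intermediate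
16 | 2-[2,4-dimethoxy-6-(2,4,6-trimethoxyphenoxy)phenoxy]-4,4',6,6'-tetramethoxy-2'-(methoxymethoxy)-1,1'-biphenyl | COc1cc(OC)cc(Oc2c(OC)cc(OC)cc2OC)c1Oc1cc(OC)cc(OC)c1-c1c(OC)cc(OC)cc1OCOC | intermediate
17 | 2'-[2,4-dimethoxy-6-(2,4,6-trimethoxyphenoxy)phenoxy]-4,4',6,6'-tetramethoxy-[1,1'-biphenyl]-2-ol | COc1cc(OC)cc(Oc2c(OC)cc(OC)cc2OC)c1Oc1cc(OC)cc(OC)c1-c1c(OC)cc(OC)cc1O | intermediate
18 | 3-bromo-2-({2'-[2,4-dimethoxy-6-(2,4,6-trimethoxyphenoxy)phenoxy]-4,4',6,6'-tetramethoxy-[1,1'-biphenyl]-2-yl}oxy)-5-methoxybenzaldehyde (right half, rings D–H) | O=Cc1cc(OC)cc(Br)c1Oc1cc(OC)cc(OC)c1-c1c(OC)cc(OC)cc1Oc1c(OC)cc(OC)cc1Oc1c(OC)cc(OC)cc1OC | intermediate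
19 | 4-(benzyloxy)-3-methoxybenzaldehyde | COc1cc(C=O)ccc1OCc1ccccc1 | starting material
20 | 4-(benzyloxy)-2-bromo-5-methoxybenzaldehyde | COc1cc(C=O)c(Br)cc1OCc1ccccc1 | intermediate
21 | 4-(benzyloxy)-2-bromo-5-methoxyphenyl formate | COc1cc(OC=O)c(Br)cc1OCc1ccccc1 | intermediate
22 | 4-(benzyloxy)-2-bromo-5-methoxyphenol | COc1cc(O)c(Br)cc1OCc1ccccc1 | intermediate
23 | 2-fluoro-4,6-dimethoxybenzaldehyde | COc1cc(F)c(C=O)c(OC)c1 | starting material
24 | 2-[4-(benzyloxy)-2-bromo-5-methoxyphenoxy]-4,6-dimethoxybenzaldehyde | COc1cc(Oc2cc(OC)c(OCc3ccccc3)cc2Br)c(C=O)c(OC)c1 | intermediate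
25 | 2-(benzyloxy)-3,7,9-trimethoxydibenzo[b,d]furan-6-carbaldehyde | O=Cc1c(OC)cc(OC)c2c1oc1cc(OC)c(OCc3ccccc3)cc12 | intermediate
26 | 2-(benzyloxy)-3,7,9-trimethoxydibenzo[b,d]furan-6-yl formate | O=COc1c(OC)cc(OC)c2c1oc1cc(OC)c(OCc3ccccc3)cc12 | intermediate
27 | 2-(benzyloxy)-3,7,9-trimethoxydibenzo[b,d]furan-6-ol | Oc1c(OC)cc(OC)c2c1oc1cc(OC)c(OCc3ccccc3)cc12 | intermediate
28 | 1-bromo-3,5-dimethoxybenzene | COc1cc(Br)cc(OC)c1 | starting material
29 | 2-(benzyloxy)-6-(3,5-dimethoxyphenoxy)-3,7,9-trimethoxydibenzo[b,d]furan | COc1cc(OC)cc(Oc2c(OC)cc(OC)c3c2oc2cc(OC)c(OCc4ccccc4)cc23)c1 | intermediate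
30 | 6-(3,5-dimethoxyphenoxy)-3,7,9-trimethoxydibenzo[b,d]furan-2-ol | COc1cc(OC)cc(Oc2c(OC)cc(OC)c3c2oc2cc(OC)c(O)cc23)c1 | intermediate
31 | 6-(3,5-dimethoxyphenoxy)-1-(hydroxymethyl)-3,7,9-trimethoxydibenzo[b,d]furan-2-ol | COc1cc(OC)cc(Oc2c(OC)cc(OC)c3c2oc2cc(OC)c(O)c(CO)c23)c1 | intermediate
32 | 6-(3,5-dimethoxyphenoxy)-2-hydroxy-3,7,9-trimethoxydibenzo[b,d]furan-1-carbaldehyde (left half, rings A–C) | COc1cc(OC)cc(Oc2c(OC)cc(OC)c3c2oc2cc(OC)c(O)c(C=O)c23)c1 | intermediate
33 | dialdehyde: 32 O-arylated at its 2-hydroxyl by ring D of 18 (formyl groups on dibenzofuran C-1 and on ring D) | COc1cc(OC)cc(Oc2c(OC)cc(OC)c3c2oc2cc(OC)c(Oc4cc(OC)cc(C=O)c4Oc4cc(OC)cc(OC)c4-c4c(OC)cc(OC)cc4Oc4c(OC)cc(OC)cc4Oc4c(OC)cc(OC)cc4OC)c(C=O)c23)c1 | intermediate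
34 | bis-formate of diphenol 35 | COc1cc(OC)cc(Oc2c(OC)cc(OC)c3c2oc2cc(OC)c(Oc4cc(OC)cc(OC=O)c4Oc4cc(OC)cc(OC)c4-c4c(OC)cc(OC)cc4Oc4c(OC)cc(OC)cc4Oc4c(OC)cc(OC)cc4OC)c(OC=O)c23)c1 | intermediate
35 | seco-diphenol: dibenzofuran-1-ol whose 2-oxygen carries ring D, ring D having a free hydroxyl para to its unsubstituted carbon next to the ether | COc1cc(OC)cc(Oc2c(OC)cc(OC)c3c2oc2cc(OC)c(Oc4cc(OC)cc(O)c4Oc4cc(OC)cc(OC)c4-c4c(OC)cc(OC)cc4Oc4c(OC)cc(OC)cc4Oc4c(OC)cc(OC)cc4OC)c(O)c23)c1 | intermediate
36 | cyclohexa-2,5-dienone: dioxin ring closed, ring D as 4-oxo-dienone with one sp3 CH(O) carbon (either configuration, lost on tautomerisation) | COc1cc(OC)cc(Oc2c(OC)cc(OC)c3c2oc2cc(OC)c4c(c23)OC2C(OC)=CC(=O)C(Oc3cc(OC)cc(OC)c3-c3c(OC)cc(OC)cc3Oc3c(OC)cc(OC)cc3Oc3c(OC)cc(OC)cc3OC)=C2O4)c1 | intermediate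
37 | pentadeca-O-methyl ether of the target (dioxin closed; free hydroxyl on ring D ortho to the ring E ether) | COc1cc(OC)cc(Oc2c(OC)cc(OC)c3c2oc2cc(OC)c4c(c23)Oc2c(OC)cc(O)c(Oc3cc(OC)cc(OC)c3-c3c(OC)cc(OC)cc3Oc3c(OC)cc(OC)cc3Oc3c(OC)cc(OC)cc3OC)c2O4)c1 | intermediate
38 | hexadecakis(O-dibromoboryl) derivative of the target (idealised borate) | BrB(Br)Oc1cc(OB(Br)Br)cc(Oc2c(OB(Br)Br)cc(OB(Br)Br)c3c2oc2cc(OB(Br)Br)c4c(c23)Oc2c(OB(Br)Br)cc(OB(Br)Br)c(Oc3cc(OB(Br)Br)cc(OB(Br)Br)c3-c3c(OB(Br)Br)cc(OB(Br)Br)cc3Oc3c(OB(Br)Br)cc(OB(Br)Br)cc3Oc3c(OB(Br)Br)cc(OB(Br)Br)cc3OB(Br)Br)c2O4)c1 | intermediate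
39 | CNP0192765.0 | Oc1cc(O)cc(Oc2c(O)cc(O)c3c2oc2cc(O)c4c(c23)Oc2c(O)cc(O)c(Oc3cc(O)cc(O)c3-c3c(O)cc(O)cc3Oc3c(O)cc(O)cc3Oc3c(O)cc(O)cc3O)c2O4)c1 | target

**Step count and risks**

Total step count: 23.
Longest linear sequence: 14 steps (5 → 6 → 8 → 9 → 10 → 11 → 13 → 15 → 16 → 17 → 18 → 33 → 35 → 37 → 39).

Steps most likely to fail:

1. Step 22 (proposed new method). The oxidant may engage the ring C phenol instead of the ring D phenol, so that ring C is oxidised towards a quinone; the product phenol may be oxidised further; or intermolecular coupling may outrun ring closure. The fallback uses known chemistry, sets out from 35 and comes back at 37. Pyridinium tribromide (2 equiv, CH2Cl2/MeOH, −20 °C) should brominate the carbon para to each free hydroxyl and give the dibromide F1. An intramolecular Ullmann etherification (CuI, N,N-dimethylglycine, Cs2CO3, dioxane, 90 °C, high dilution), the classical closure of 2-(2-bromophenoxy)phenols to dibenzodioxins, should then join the ring C phenoxide to the ring D bromide and give the bromo-dioxin F2. Hydrodebromination (H2, Pd/C, Et3N, EtOAc) removes the remaining ring C bromide, and any adventitious aryl bromide, to give 37.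

2. Step 20. C–O bond formation may be too slow because the phenoxide of 32 is chelated by its neighbouring formyl group and flanked on both sides, so that reduction of the aryl bromide and thermal decomposition of the aldehydes compete. The fallback reverses the roles at copper; it sets out from 18 and comes back at 33. Miyaura borylation of 18 (B2pin2, Pd(dppf)Cl2, KOAc, dioxane, 90 °C) should give the pinacol boronate F3. A Chan–Evans–Lam oxidative coupling of F3 with 32 (Cu(OAc)2, pyridine, 4 Å molecular sieves, air, CH2Cl2, rt) then gives 33 at room temperature.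

3. Step 19. Delivery of formaldehyde into the crowded bay position of the dibenzofuran may fail, leaving the phenol unchanged or diverting the intermediate benzyl alcohol into oligomeric ethers. The fallback replaces electrophilic formylation by halogen–metal exchange; it sets out from 30 and comes back at 32. Amine-catalysed ortho-bromination (NBS, i-Pr2NH cat., CH2Cl2, −78 °C) should give the bromophenol F4. Deprotonation with NaH, bromine–lithium exchange with t-BuLi at −78 °C in THF and a DMF quench then give 32.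

**Further compounds**

F1 | step 22 | dibromide of 35 (bromine on the ring D carbon para to its hydroxyl and on dibenzofuran C-4 of ring C) | COc1cc(OC)cc(Oc2c(OC)cc(OC)c3c2oc2c(Br)c(OC)c(Oc4c(Br)c(OC)cc(O)c4Oc4cc(OC)cc(OC)c4-c4c(OC)cc(OC)cc4Oc4c(OC)cc(OC)cc4Oc4c(OC)cc(OC)cc4OC)c(O)c23)c1
F2 | step 22 | bromo-dioxin: 37 carrying bromine on dibenzofuran C-4 of ring C | COc1cc(OC)cc(Oc2c(OC)cc(OC)c3c2oc2c(Br)c(OC)c4c(c23)Oc2c(OC)cc(O)c(Oc3cc(OC)cc(OC)c3-c3c(OC)cc(OC)cc3Oc3c(OC)cc(OC)cc3Oc3c(OC)cc(OC)cc3OC)c2O4)c1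
F3 | step 20 | pinacol boronate of 18: 2-({2'-[2,4-dimethoxy-6-(2,4,6-trimethoxyphenoxy)phenoxy]-4,4',6,6'-tetramethoxy-[1,1'-biphenyl]-2-yl}oxy)-5-methoxy-3-(4,4,5,5-tetramethyl-1,3,2-dioxaborolan-2-yl)benzaldehyde | O=Cc1cc(OC)cc(B2OC(C)(C)C(C)(C)O2)c1Oc1cc(OC)cc(OC)c1-c1c(OC)cc(OC)cc1Oc1c(OC)cc(OC)cc1Oc1c(OC)cc(OC)cc1OC
F4 | step 19 | 1-bromo-6-(3,5-dimethoxyphenoxy)-3,7,9-trimethoxydibenzo[b,d]furan-2-ol | COc1cc(OC)cc(Oc2c(OC)cc(OC)c3c2oc2cc(OC)c(O)c(Br)c23)c1
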